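**Retrosynthetic overview**

1. Locants: tetralin C1 (CH–aryl), C2 and C3 (CH–CH3), C4 (CH2), C4a/C8a (fusion atoms of ring A; C6 OMe, C7 OH); ring B = guaiacyl ring on C1; ring C = guaiacyl ring of the side chain.
2. Endgame: ring B phenol + ethyl (S)-lactate (Mitsunobu, inversion), one-pot Weinreb amide/aryl Grignard to the aryl ketone, chelation-controlled reduction (erythro), hydrogenolysis of both benzyl ethers.
3. Tetralin ring (closed second): C1–C8a by ionising the benzylic C1–O bond of a temporary oxolane (quinone-methide cation of ring B), ring A attacking para to its OMe; the freed CH2OH on C3 is then reduced to CH3.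
4. Oxolane ring (closed first, not in the target): one nickel-catalysed operation on an O-allyl 2-bromo-1-arylpropyl ether forms C2–C3 (5-exo radical closure) and C4–C4a (capture of the primary C4 radical by the ring A aryl bromide).
5. Enabling feature: C1 is benzylic to ring B (para oxygen) and is the atom that ends up bonded to C8a of ring A. It can therefore first carry an allyloxy group that ties C3/C4 to C2 through the future C3-methyl carbon, relays the one catalyst-set centre (C1, CBS reduction) to C2 and C3, and finally departs as the leaving group.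

Key step: step 6

Remark: the bromoketone, the bromohydrin and the bromo ether are carried as mixtures of C2 epimers, because C2 becomes a planar radical in the key step and is set anew there.

**Route**

Step 1
Reactants: 1 4-bromo-2-methoxyphenol
Product: 2 1-(benzyloxy)-4-bromo-2-methoxybenzene
Conditions: BnBr, K2CO3, DMF, rt
Reagents that add atoms: benzyl bromide, BrCc1ccccc1
Why: Williamson ether synthesis of a phenoxide with a benzylic bromide; the same aryl bromide later supplies ring A (step 6) and ring C (step 11).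

Step 2
Reactants: 3 1-(4-hydroxy-3-methoxyphenyl)propan-1-one
Product: 4 2-methoxy-4-propanoylphenyl acetate
Conditions: Ac2O, Et3N, DMAP (cat.), CH2Cl2, 0 °C to rt
Reagents that add atoms: acetic anhydride, CC(=O)OC(C)=O
Why: O-acetylation of the phenol; the acetate keeps ring B electron-poor enough that benzylic C1 should not ionise in steps 4 to 6, and it is removed in step 7 exactly when ionisation is wanted.

Step 3
Reactants: 4 2-methoxy-4-propanoylphenyl acetate
Product: 5 4-(2-bromopropanoyl)-2-methoxyphenyl acetate (racemic)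
Conditions: CuBr2 (2.1 equiv), EtOAc, reflux
Reagents that add atoms: copper dibromide, Br[Cu]Br
Why: α-bromination of an aryl ketone through its enol with CuBr2, which should spare the deactivated ring; the C2 configuration is irrelevant.

Step 4
Reactants: 5 4-(2-bromopropanoyl)-2-methoxyphenyl acetate
Product: 6 4-[(1R)-2-bromo-1-hydroxypropyl]-2-methoxyphenyl acetate (C2 epimers)
Conditions: (R)-2-methyl-CBS-oxazaborolidine (10 mol%), BH3·SMe2, THF, −20 °C; MeOH quench
Reagents that add atoms: none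
Why: Corey–Bakshi–Shibata reduction, in which catalyst-controlled hydride delivery with ring B as the large group should set C1 as R in both C2 epimers, as known for α-halo aryl ketones.

Step 5
Reactants: 6 4-[(1R)-2-bromo-1-hydroxypropyl]-2-methoxyphenyl acetate; 7 prop-2-en-1-yl 2,2,2-trichloroethanimidate
Product: 8 4-[(1R)-2-bromo-1-(prop-2-en-1-yloxy)propyl]-2-methoxyphenyl acetate (C2 epimers)
Conditions: TfOH (5 mol%), CH2Cl2–cyclohexane, 0 °C
Reagents that add atoms: none
Why: acid-catalysed O-alkylation with a trichloroacetimidate, used for base-sensitive halohydrins because no alkoxide (and so no epoxide) is formed; C1 is not a reacting centre, and the acetoxy ring and β-bromine disfavour its ionisation.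

Step 6
Reactants: 8 4-[(1R)-2-bromo-1-(prop-2-en-1-yloxy)propyl]-2-methoxyphenyl acetate; 2 1-(benzyloxy)-4-bromo-2-methoxybenzene
Product: 9 4-[(2S,3S,4R)-4-{[4-(benzyloxy)-3-methoxyphenyl]methyl}-3-methyloxolan-2-yl]-2-methoxyphenyl acetate
Conditions: NiBr2·dme (10 mol%), 4,4'-di-tert-butyl-2,2'-bipyridine (12 mol%), Zn dust (3 equiv), NaI (0.5 equiv), DMA, 30 °C; 2 in excess (2 equiv)
Reagents that add atoms: none
Why: This is the known nickel-catalysed reductive radical cyclisation/aryl cross-coupling of alkene-tethered alkyl bromides with aryl halides (a cross-electrophile 1,2-dicarbofunctionalisation): zerovalent nickel, made from NiBr2 and Zn, adds 2 oxidatively, and a monovalent nickel species abstracts bromine from 8 to give the C2 radical, so both C2 epimers converge. The radical closes the temporary oxolane ring in the 5-exo-trig mode (3-oxahex-5-enyl radical) onto the internal alkene carbon, which forms C2–C3 and leaves a primary radical on C4; capture of this radical by the aryl–nickel species and reductive elimination from trivalent nickel forms C4–C4a. In the chair-like Beckwith–Houk transition state the ring B aryl on C1 sits pseudo-equatorial, so the new CH2 on C3 should go trans to that aryl and cis to the methyl on the radical carbon; the single C1 centre (R) thus controls both new centres, C2 (S) and C3 (R), giving the 2,3-trans-3,4-cis oxolane. The step needs cyclisation before aryl capture (secured by the fast 5-exo closure of the oxygen-containing tether and the low nickel loading), cross-coupling over homocoupling (excess 2, NaI), and exo regiochemistry (the tether length places only the internal carbon within reach of a five-membered closure). The aryl acetate, the benzyl ether and the methyl ethers should be inert; minor diastereomers would be removed by chromatography here or after step 7.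

Step 7
Reactants: 9 4-[(2S,3S,4R)-4-{[4-(benzyloxy)-3-methoxyphenyl]methyl}-3-methyloxolan-2-yl]-2-methoxyphenyl acetate
Product: 11 4-[(1S,2R,3R)-7-(benzyloxy)-3-(hydroxymethyl)-6-methoxy-2-methyl-1,2,3,4-tetrahydronaphthalen-1-yl]-2-methoxyphenol, via free phenol 10 (not isolated)
Conditions: HCl (1.25 M in MeOH), 50 °C
Reagents that add atoms: none
Why: acid methanolysis removes the acetate, the para-hydroxyl of ring B then lets the benzylic C1–O bond ionise (protonated quinone methide, any methanol adduct re-ionises), and ring A attacks through C8a, para to its OMe, in a six-membered Friedel–Crafts closure of the type that turns 2-aryl-4-benzyloxolane lignans into aryltetralins; C1 is set anew trans to the C2 methyl (aryl pseudo-equatorial), and the oxolane oxygen ends as the CH2OH on C3.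

Step 8
Reactants: 11 4-[(1S,2R,3R)-7-(benzyloxy)-3-(hydroxymethyl)-6-methoxy-2-methyl-1,2,3,4-tetrahydronaphthalen-1-yl]-2-methoxyphenol
Product: 12 4-[(1S,2R,3R)-7-(benzyloxy)-3-(iodomethyl)-6-methoxy-2-methyl-1,2,3,4-tetrahydronaphthalen-1-yl]-2-methoxyphenol
Conditions: I2, PPh3, imidazole, CH2Cl2, 0 °C to rt
Reagents that add atoms: iodine, II
Why: Appel iodination, which converts the primary alcohol through its alkoxyphosphonium salt and should leave the phenol untouched because an aryl C–O bond cannot be displaced.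

Step 9
Reactants: 12 4-[(1S,2R,3R)-7-(benzyloxy)-3-(iodomethyl)-6-methoxy-2-methyl-1,2,3,4-tetrahydronaphthalen-1-yl]-2-methoxyphenol
Product: 13 4-[(1S,2S,3R)-7-(benzyloxy)-6-methoxy-2,3-dimethyl-1,2,3,4-tetrahydronaphthalen-1-yl]-2-methoxyphenol
Conditions: Bu3SnH, AIBN (cat.), toluene, 80 °C
Reagents that add atoms: none
Why: radical-chain hydrodeiodination of a primary iodide, which turns the tether carbon into the C3 methyl without touching the phenol, the benzyl ether or any stereocentre.

Step 10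
Reactants: 13 4-[(1S,2S,3R)-7-(benzyloxy)-6-methoxy-2,3-dimethyl-1,2,3,4-tetrahydronaphthalen-1-yl]-2-methoxyphenol; 14 ethyl (2S)-2-hydroxypropanoate
Product: 15 ethyl (2R)-2-{4-[(1S,2S,3R)-7-(benzyloxy)-6-methoxy-2,3-dimethyl-1,2,3,4-tetrahydronaphthalen-1-yl]-2-methoxyphenoxy}propanoate
Conditions: PPh3, DIAD, THF, 0 °C to rt
Reagents that add atoms: none
Why: Mitsunobu etherification of the only free phenol with the lactate hydroxyl, an SN2 displacement with clean inversion that turns the bought (S) centre into the (R) aryloxy centre of the side chain.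

Step 11
Reactants: 15 ethyl (2R)-2-{4-[(1S,2S,3R)-7-(benzyloxy)-6-methoxy-2,3-dimethyl-1,2,3,4-tetrahydronaphthalen-1-yl]-2-methoxyphenoxy}propanoate; 2 1-(benzyloxy)-4-bromo-2-methoxybenzene
Product: 18 (2R)-1-[4-(benzyloxy)-3-methoxyphenyl]-2-{4-[(1S,2S,3R)-7-(benzyloxy)-6-methoxy-2,3-dimethyl-1,2,3,4-tetrahydronaphthalen-1-yl]-2-methoxyphenoxy}propan-1-one, via Weinreb amide 16 (not isolated), via arylmagnesium bromide 17 (not isolated)
Conditions: MeNH(OMe)·HCl, iPrMgCl, THF, −20 °C; then 17 (made apart from 2, Mg, THF), −20 to 0 °C; aq. NH4Cl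
Reagents that add atoms: N,O-dimethylhydroxylamine hydrochloride, CNOC.Cl (atoms stay in 16 only); magnesium, [Mg] (atoms stay in 17 only)
Why: ester aminolysis by the magnesium amide gives the Weinreb amide, whose stable chelated tetrahedral adduct with the aryl Grignard releases the ketone only on work-up, so over-addition and enolisation of the α-aryloxy centre should be avoided.

Step 12
Reactants: 18 (2R)-1-[4-(benzyloxy)-3-methoxyphenyl]-2-{4-[(1S,2S,3R)-7-(benzyloxy)-6-methoxy-2,3-dimethyl-1,2,3,4-tetrahydronaphthalen-1-yl]-2-methoxyphenoxy}propan-1-one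
Product: 19 (1S,2R)-1-[4-(benzyloxy)-3-methoxyphenyl]-2-{4-[(1S,2S,3R)-7-(benzyloxy)-6-methoxy-2,3-dimethyl-1,2,3,4-tetrahydronaphthalen-1-yl]-2-methoxyphenoxy}propan-1-ol
Conditions: Zn(BH4)2, Et2O, −30 to 0 °C
Reagents that add atoms: none
Why: chelation-controlled (Cram chelate) reduction, in which zinc bridges the carbonyl and the α-aryloxy oxygen and hydride enters from the face of the small α-hydrogen, which for the (R) ketone should give the (1S,2R) erythro alcohol.

Step 13
Reactants: 19 (1S,2R)-1-[4-(benzyloxy)-3-methoxyphenyl]-2-{4-[(1S,2S,3R)-7-(benzyloxy)-6-methoxy-2,3-dimethyl-1,2,3,4-tetrahydronaphthalen-1-yl]-2-methoxyphenoxy}propan-1-ol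
Product: 20 4-[(1S,2R)-1-hydroxy-2-{4-[(1S,2S,3R)-7-hydroxy-6-methoxy-2,3-dimethyl-1,2,3,4-tetrahydronaphthalen-1-yl]-2-methoxyphenoxy}propyl]-2-methoxyphenol (target)
Conditions: H2 (1 atm), 10% Pd/C, EtOAc–MeOH, rt
Reagents that add atoms: none
Why: hydrogenolysis of the two aryl benzyl ethers under neutral conditions, which with monitoring should leave the benzylic alcohol and the alkyl aryl ether intact.

**Compound list**

1 | 4-bromo-2-methoxyphenol | COc1cc(Br)ccc1O | starting material
2 | 1-(benzyloxy)-4-bromo-2-methoxybenzene | COc1cc(Br)ccc1OCc1ccccc1 | intermediate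
3 | 1-(4-hydroxy-3-methoxyphenyl)propan-1-one | CCC(=O)c1ccc(O)c(OC)c1 | starting material
4 | 2-methoxy-4-propanoylphenyl acetate | CCC(=O)c1ccc(OC(C)=O)c(OC)c1 | intermediate
5 | 4-(2-bromopropanoyl)-2-methoxyphenyl acetate (racemic) | CC(Br)C(=O)c1ccc(OC(C)=O)c(OC)c1 | intermediate
6 | 4-[(1R)-2-bromo-1-hydroxypropyl]-2-methoxyphenyl acetate (C2 epimers) | CC(=O)Oc1ccc(cc1OC)[C@@H](O)C(C)Br | intermediate
7 | prop-2-en-1-yl 2,2,2-trichloroethanimidate | C=CCOC(=N)C(Cl)(Cl)Cl | starting material
8 | 4-[(1R)-2-bromo-1-(prop-2-en-1-yloxy)propyl]-2-methoxyphenyl acetate (C2 epimers) | CC(=O)Oc1ccc(cc1OC)[C@@H](OCC=C)C(C)Br | intermediate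
9 | 4-[(2S,3S,4R)-4-{[4-(benzyloxy)-3-methoxyphenyl]methyl}-3-methyloxolan-2-yl]-2-methoxyphenyl acetate | CC(=O)Oc1ccc(cc1OC)[C@H]2OC[C@H](Cc3ccc(OCc4ccccc4)c(OC)c3)[C@@H]2C | intermediate
10 | 4-[(2S,3S,4R)-4-{[4-(benzyloxy)-3-methoxyphenyl]methyl}-3-methyloxolan-2-yl]-2-methoxyphenol | Oc1ccc(cc1OC)[C@H]2OC[C@H](Cc3ccc(OCc4ccccc4)c(OC)c3)[C@@H]2C | intermediate
11 | 4-[(1S,2R,3R)-7-(benzyloxy)-3-(hydroxymethyl)-6-methoxy-2-methyl-1,2,3,4-tetrahydronaphthalen-1-yl]-2-methoxyphenol | COc1cc(ccc1O)[C@H]1c2cc(OCc3ccccc3)c(OC)cc2C[C@@H](CO)[C@@H]1C | intermediate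
12 | 4-[(1S,2R,3R)-7-(benzyloxy)-3-(iodomethyl)-6-methoxy-2-methyl-1,2,3,4-tetrahydronaphthalen-1-yl]-2-methoxyphenol | COc1cc(ccc1O)[C@H]1c2cc(OCc3ccccc3)c(OC)cc2C[C@@H](CI)[C@@H]1C | intermediate
13 | 4-[(1S,2S,3R)-7-(benzyloxy)-6-methoxy-2,3-dimethyl-1,2,3,4-tetrahydronaphthalen-1-yl]-2-methoxyphenol | COc1cc(ccc1O)[C@H]1c2cc(OCc3ccccc3)c(OC)cc2C[C@@H](C)[C@@H]1C | intermediate
14 | ethyl (2S)-2-hydroxypropanoate | C[C@H](O)C(=O)OCC | starting material
15 | ethyl (2R)-2-{4-[(1S,2S,3R)-7-(benzyloxy)-6-methoxy-2,3-dimethyl-1,2,3,4-tetrahydronaphthalen-1-yl]-2-methoxyphenoxy}propanoate | CCOC(=O)[C@@H](C)Oc1ccc(cc1OC)[C@H]1c2cc(OCc3ccccc3)c(OC)cc2C[C@@H](C)[C@@H]1C | intermediate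
16 | (2R)-2-{4-[(1S,2S,3R)-7-(benzyloxy)-6-methoxy-2,3-dimethyl-1,2,3,4-tetrahydronaphthalen-1-yl]-2-methoxyphenoxy}-N-methoxy-N-methylpropanamide | CON(C)C(=O)[C@@H](C)Oc1ccc(cc1OC)[C@H]1c2cc(OCc3ccccc3)c(OC)cc2C[C@@H](C)[C@@H]1C | intermediate
17 | [4-(benzyloxy)-3-methoxyphenyl]magnesium bromide | COc1cc([Mg]Br)ccc1OCc1ccccc1 | intermediate
18 | (2R)-1-[4-(benzyloxy)-3-methoxyphenyl]-2-{4-[(1S,2S,3R)-7-(benzyloxy)-6-methoxy-2,3-dimethyl-1,2,3,4-tetrahydronaphthalen-1-yl]-2-methoxyphenoxy}propan-1-one | COc1cc(ccc1OCc1ccccc1)C(=O)[C@@H](C)Oc1ccc(cc1OC)[C@H]1c2cc(OCc3ccccc3)c(OC)cc2C[C@@H](C)[C@@H]1C | intermediate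
19 | (1S,2R)-1-[4-(benzyloxy)-3-methoxyphenyl]-2-{4-[(1S,2S,3R)-7-(benzyloxy)-6-methoxy-2,3-dimethyl-1,2,3,4-tetrahydronaphthalen-1-yl]-2-methoxyphenoxy}propan-1-ol | COc1cc(ccc1OCc1ccccc1)[C@H](O)[C@@H](C)Oc1ccc(cc1OC)[C@H]1c2cc(OCc3ccccc3)c(OC)cc2C[C@@H](C)[C@@H]1C | intermediate
20 | 4-[(1S,2R)-1-hydroxy-2-{4-[(1S,2S,3R)-7-hydroxy-6-methoxy-2,3-dimethyl-1,2,3,4-tetrahydronaphthalen-1-yl]-2-methoxyphenoxy}propyl]-2-methoxyphenol | COc1cc([C@H](O)[C@@H](C)Oc2ccc([C@H]3c4cc(O)c(OC)cc4C[C@@H](C)[C@@H]3C)cc2OC)ccc1O | target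

**Step count and risks**

Total step count: 13. Longest linear sequence: 12 steps (steps 2 to 13, from 3).

Step 6 (key step). What may go wrong: the C2 radical may be captured by aryl–nickel before it cyclises (open-chain arylation), the aryl bromide may homocouple, or facial selectivity in the 5-exo closure may be poor. The fallback makes the same two bonds in separate, individually known operations. Starting from 8, Finkelstein exchange (NaI, acetone, reflux) should give 4-[(1R)-2-iodo-1-(prop-2-en-1-yloxy)propyl]-2-methoxyphenyl acetate F1. Iodine-atom-transfer radical cyclisation (Et3B, air, benzene, rt) should then give 4-[(2S,3S,4R)-4-(iodomethyl)-3-methyloxolan-2-yl]-2-methoxyphenyl acetate F2, with no metal competing for the radical and with the chance to separate diastereomers. Nickel-catalysed cross-electrophile coupling of this primary iodide with 2 (NiBr2·dme, 4,4'-di-tert-butyl-2,2'-bipyridine, Zn, DMA) returns to the route at 9.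

Step 5. What may go wrong: acid-promoted ionisation at benzylic C1 (loss of configuration, elimination) or incomplete alkylation of the hindered secondary alcohol. The fallback forms the C1–O bond by epoxide opening instead of O-alkylation. Starting from 5, reduction with the enantiomeric (S)-2-methyl-CBS-oxazaborolidine and BH3·SMe2 should give 4-[(1S)-2-bromo-1-hydroxypropyl]-2-methoxyphenyl acetate F3. K2CO3 in dry acetone should close it to 2-methoxy-4-[(2S)-3-methyloxiran-2-yl]phenyl acetate F4. Opening at the benzylic carbon with allyl alcohol (BF3·OEt2 cat., CH2Cl2, −40 °C, inversion at C1) should give 4-[(1R)-2-hydroxy-1-(prop-2-en-1-yloxy)propyl]-2-methoxyphenyl acetate F5. Appel bromination of the C2 hydroxyl (CBr4, PPh3, CH2Cl2) returns to the route at 8.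

Step 12. What may go wrong: incomplete chelation of zinc between the carbonyl and the aryloxy oxygen, hence poor facial selectivity and an erythro/threo mixture. The fallback uses Felkin-controlled reduction followed by inversion. Starting from 18, LiBH(s-Bu)3 (THF, −78 °C) should give the threo alcohol (1R,2R)-1-[4-(benzyloxy)-3-methoxyphenyl]-2-{4-[(1S,2S,3R)-7-(benzyloxy)-6-methoxy-2,3-dimethyl-1,2,3,4-tetrahydronaphthalen-1-yl]-2-methoxyphenoxy}propan-1-ol F6. Mitsunobu inversion with 4-nitrobenzoic acid (PPh3, DIAD, THF) should give (1S,2R)-1-[4-(benzyloxy)-3-methoxyphenyl]-2-{4-[(1S,2S,3R)-7-(benzyloxy)-6-methoxy-2,3-dimethyl-1,2,3,4-tetrahydronaphthalen-1-yl]-2-methoxyphenoxy}propyl 4-nitrobenzoate F7. Methanolysis (K2CO3, MeOH) returns to the route at 19.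

**Further compounds**

F1 | step 6 | 4-[(1R)-2-iodo-1-(prop-2-en-1-yloxy)propyl]-2-methoxyphenyl acetate | CC(=O)Oc1ccc(cc1OC)[C@@H](OCC=C)C(C)I
F2 | step 6 | 4-[(2S,3S,4R)-4-(iodomethyl)-3-methyloxolan-2-yl]-2-methoxyphenyl acetate | CC(=O)Oc1ccc(cc1OC)[C@H]2OC[C@H](CI)[C@@H]2C
F3 | step 5 | 4-[(1S)-2-bromo-1-hydroxypropyl]-2-methoxyphenyl acetate | CC(=O)Oc1ccc(cc1OC)[C@H](O)C(C)Br
F4 | step 5 | 2-methoxy-4-[(2S)-3-methyloxiran-2-yl]phenyl acetate | CC(=O)Oc1ccc(cc1OC)[C@@H]2OC2C
F5 | step 5 | 4-[(1R)-2-hydroxy-1-(prop-2-en-1-yloxy)propyl]-2-methoxyphenyl acetate | CC(=O)Oc1ccc(cc1OC)[C@@H](OCC=C)C(C)O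
F6 | step 12 | (1R,2R)-1-[4-(benzyloxy)-3-methoxyphenyl]-2-{4-[(1S,2S,3R)-7-(benzyloxy)-6-methoxy-2,3-dimethyl-1,2,3,4-tetrahydronaphthalen-1-yl]-2-methoxyphenoxy}propan-1-ol | COc1cc(ccc1OCc1ccccc1)[C@@H](O)[C@@H](C)Oc1ccc(cc1OC)[C@H]1c2cc(OCc3ccccc3)c(OC)cc2C[C@@H](C)[C@@H]1C
F7 | step 12 | (1S,2R)-1-[4-(benzyloxy)-3-methoxyphenyl]-2-{4-[(1S,2S,3R)-7-(benzyloxy)-6-methoxy-2,3-dimethyl-1,2,3,4-tetrahydronaphthalen-1-yl]-2-methoxyphenoxy}propyl 4-nitrobenzoate | COc1cc(ccc1OCc1ccccc1)[C@H](OC(=O)c1ccc(cc1)[N+](=O)[O-])[C@@H](C)Oc1ccc(cc1OC)[C@H]1c2cc(OCc3ccccc3)c(OC)cc2C[C@@H](C)[C@@H]1C
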